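We begin from two constants read off the runs: a ratio between the gamma and epsilon runs, and from it a stop quotient. The flask asked about is the gamma run followed on to 8.0 min.

| flask | starting material | second substrate | reagent | free catalyst | remark | time |
|---|---|---|---|---|---|---|
| gamma | 0.30 M | 0.30 M | 0.36 M | 0.30 mM | the very flask that is asked about, followed so far |  |
| epsilon | 0.30 M | 0.15 M | 0.36 M | 0.30 mM | run made earlier |  |
| flask | 0.30 M | 0.300 M | 0.360 M | 0.30 mM |  | 8.0 min |

gamma run (percent of the starting material charged)

| time / s | starting material / % | target / % |
|---|---|---|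
| 10.0 | 81.9 | 16.5 |
| 12.0 | 79.8 | 20.3 |
| 25.0 | 66.5 | 33.4 |
| 40.0 | 56.1 | 43.1 |
| 50.0 | 52.9 | 46.9 |
| 60.0 | 49.9 | 49.6 |
| 80.0 | 46.5 | 52.2 |

epsilon run (percent of the starting material charged)

| time / min | starting material / % | target / % |
|---|---|---|
| 0.417 | 63.0 | 36.2 |
| 0.667 | 53.3 | 46.4 |
| 1.00 | 46.0 | 53.1 |
| 1.50 | 42.5 | 57.8 |
| 2.50 | 38.3 | 60.9 |
| 4.00 | 38.6 | 61.3 |
| 6.00 | 37.6 | 61.3 |

(readings scatter by 0.5 percentage points)

- the analysis behind the earlier runs scatters by 0.5 percentage points, standard deviation

1. share of the starting material used up at 8.0 min
2. target at 8.0 min, in percent of the starting material charged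

1. With the main step by itself, starting material + reagent to target, and 1.20 equivalents of reagent, the ceiling on target is 100 %.

2. Adding the stall seen in the epsilon run lowers this: its target lies flat from 2.50 min to 6.00 min, and its last readings average P∞ = 61.2 %.

3. Adding the doubled second substrate lowers it again. The target in gamma over the target in epsilon at equal times, ρ, reads 0.923 at 25.0 s, 0.929 at 40.0 s and 0.934 at 60.0 s. We freeze it at 0.929, so our reckoning puts the flask's target at 56.8 %. Starting material and target summed to 99.5 % at 60.0 s, so we expect the same figure for conversion.

4. With x the target concentration at the stop and cA and cB the charges of starting material and reagent, we define the stop quotient W = x/((cA − x)(cB − x)), target over the starting material and reagent left, reagent being counted as charge minus target. For this second substrate charge, W = 6.93 M⁻¹.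

The forecast gives 57 % conversion and 56.5 % target, expecting that “By 8 min the flask should be flat”. The flask gives 57.0 % and 56.8 %.

    starting material + free catalyst ⇌ catalyst intermediate A (K = 8.10 M⁻¹, k = 300 M⁻¹ s⁻¹)
    reagent + catalyst intermediate A ⇌ free catalyst + target (K = 2.50, k = 130 M⁻¹ s⁻¹)
    second substrate + free catalyst ⇌ catalyst intermediate B (K = 1.50 M⁻¹, k = 290 M⁻¹ s⁻¹)
    reagent + catalyst intermediate B → free catalyst + second product (k = 180 M⁻¹ s⁻¹)
    catalyst intermediate A + target → spent catalyst (k = 0.240 M⁻¹ s⁻¹)

The flask's own values give W = 6.98 M⁻¹. W is our bookkeeping and stands nowhere in these equations: at 8.00 min the flask held 0.101 M of second product, which our count of reagent leaves out, and spent catalyst stood at >99.9 % of the catalyst charged. We hold W for a neighbour flask, the same except that reagent is cut to 0.090 M, which makes it the limiting reagent at 0.300 equiv. Solving the definition for x with that charge gives target 18.8 %. That neighbour flask gave 18.1 %, with 82 % of its starting material and 10 % of its reagent left.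

All runs come from a simulation for substances that don't exist; the scatter is artificial.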